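**Plan**
Retrosynthesis: the O1–C8a aryl ether bond of ring C is cut first (back to an ortho-fluoroaryl ketone with a free C2 hydroxyl), then the C2–C3 and C3–O bonds are cut together, leaving a ring A diazoketone, 4-methoxybenzyl alcohol and a ring B aldehyde.
Enabling feature: C3 carries a hydroxyl and lies between the C4 ketone and the C2 carbinol carbon, so it can be a carbenoid carbon that takes up first an oxygen nucleophile and then an aldehyde.
Forward: ring A (from 4-bromo-3-fluorophenol) and ring B (from 3,5-dibromo-4-hydroxybenzaldehyde) are prenylated separately and joined with the alcohol in one three-component step to the open C2–C3 chain; ring C closes last by displacement of fluoride by the C2 oxygen, then the PMB and MOM groups are removed.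
Stereochemistry: C2 and C3 are set together in the three-component step by a chiral phosphoric acid as the anti (2R,3R) pair; ring closure breaks no bond at either centre, and trans is also the thermodynamic arrangement at C3.

Key step: step 7

Assumption: flavanone numbering (O1, C2, C3, C4; rings A, B, C) is used for all intermediates; TRIP, 3,3′-bis(2,4,6-triisopropylphenyl)-1,1′-binaphthyl-2,2′-diyl hydrogen phosphate, is taken as whichever antipode leads to the (2R,3R) adduct.

**Step 1**
Reactants: 1 4-bromo-3-fluorophenol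
Product: 2 1-bromo-2-fluoro-4-(methoxymethoxy)benzene
Conditions: NaH, MOMCl, THF, 0 °C to rt
Reagents that add atoms: chloromethyl methyl ether (MOMCl), COCCl
Why: Williamson O-alkylation of the phenoxide formed with NaH by the reactive α-chloro ether should give the aryl MOM ether, which is stable to the bases used later and directs the lithiation of step 2.

**Step 2**
Reactants: 2 1-bromo-2-fluoro-4-(methoxymethoxy)benzene; 3 prenyl bromide (1-bromo-3-methylbut-2-ene)
Product: 5 1-bromo-2-fluoro-4-(methoxymethoxy)-3-(3-methylbut-2-en-1-yl)benzene, via aryllithium 4 (not isolated)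
Conditions: LiN(iPr)2, THF, −78 °C; then CuBr·SMe2 (10 mol%), 3, −78 to −40 °C
Reagents that add atoms: none
Why: Directed ortho-metalation: the hydrogen flanked by fluorine and the MOM ether is by far the most acidic and LiN(iPr)2 does not exchange the bromide, so aryllithium 4 should form cleanly at −78 °C (below the temperature at which LiF is lost) and its copper-catalysed allylic substitution at the primary carbon of 3 should give the linear prenyl group.

**Step 3**
Reactants: 5 1-bromo-2-fluoro-4-(methoxymethoxy)-3-(3-methylbut-2-en-1-yl)benzene; 6 N-methoxy-N-methylacetamide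
Product: 8 1-[2-fluoro-4-(methoxymethoxy)-3-(3-methylbut-2-en-1-yl)phenyl]ethan-1-one, via aryllithium 7 (not isolated)
Conditions: n-BuLi, THF, −78 °C; then 6, −78 to −40 °C; AcOH quench
Reagents that add atoms: none
Why: Bromine–lithium exchange is fast at −78 °C and the Weinreb ketone synthesis stops at the chelated tetrahedral adduct, so the methyl ketone should form without over-addition and without loss of LiF from the ortho-fluoro aryllithium.

**Step 4**
Reactants: 8 1-[2-fluoro-4-(methoxymethoxy)-3-(3-methylbut-2-en-1-yl)phenyl]ethan-1-one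
Product: 10 2-diazo-1-[2-fluoro-4-(methoxymethoxy)-3-(3-methylbut-2-en-1-yl)phenyl]ethan-1-one, via trifluoroacetyl diketone 9 (not isolated)
Conditions: LiN(SiMe3)2, CF3CO2CH2CF3, THF, −78 °C; AcOH quench; then 4-acetamidobenzenesulfonyl azide, Et3N, H2O, MeCN, rt
Reagents that add atoms: 4-acetamidobenzenesulfonyl azide, CC(=O)Nc1ccc(cc1)S(=O)(=O)N=[N+]=[N-]; 2,2,2-trifluoroethyl trifluoroacetate, O=C(OCC(F)(F)F)C(F)(F)F (its trifluoroacetyl group is carried by 9 only)
Why: Deacylative Regitz diazo transfer: Claisen trifluoroacetylation of the ketone enolate makes the methyl group acidic enough for the sulfonyl azide to transfer N2 with loss of the trifluoroacetyl group, a sequence that needs neither an acid chloride nor diazomethane and so spares the MOM ether and the prenyl double bond from HCl.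

**Step 5**
Reactants: 11 3,5-dibromo-4-hydroxybenzaldehyde
Product: 12 3,5-dibromo-4-(methoxymethoxy)benzaldehyde
Conditions: MOMCl, K2CO3, DMF, 0 °C to rt
Reagents that add atoms: chloromethyl methyl ether (MOMCl), COCCl
Why: Williamson O-alkylation: the acidic dibromophenol is fully ionised by K2CO3 and the small, reactive MOMCl should alkylate the oxygen despite the two ortho bromine atoms.

**Step 6**
Reactants: 12 3,5-dibromo-4-(methoxymethoxy)benzaldehyde; 13 tributyl(3-methylbut-2-en-1-yl)stannane
Product: 15 4-(methoxymethoxy)-3,5-bis(3-methylbut-2-en-1-yl)benzaldehyde, via monoprenyl bromide 14 (not isolated)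
Conditions: Pd(PPh3)4 (10 mol%), 13 (2.5 equiv), DMF, 100 °C
Reagents that add atoms: none
Why: Twofold Stille coupling: both C–Br bonds are activated for oxidative addition by the para formyl group, the aldehyde is inert to the stannane without a Lewis acid, and reductive elimination from the less hindered primary terminus of the prenylpalladium intermediate should give the linear prenyl groups.

**Step 7**
Reactants: 10 2-diazo-1-[2-fluoro-4-(methoxymethoxy)-3-(3-methylbut-2-en-1-yl)phenyl]ethan-1-one; 16 4-methoxybenzyl alcohol; 15 4-(methoxymethoxy)-3,5-bis(3-methylbut-2-en-1-yl)benzaldehyde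
Product: 18 (2R,3R)-1-[2-fluoro-4-(methoxymethoxy)-3-(3-methylbut-2-en-1-yl)phenyl]-3-hydroxy-2-[(4-methoxyphenyl)methoxy]-3-[4-(methoxymethoxy)-3,5-bis(3-methylbut-2-en-1-yl)phenyl]propan-1-one, via oxonium ylide 17 (not isolated)
Conditions: Rh2(OAc)4 (2 mol%), TRIP (10 mol%, as the single enantiomer that leads to 18), 4 Å MS, CH2Cl2, 0 °C; 10 added over 3 h to 15 (2 equiv) and 16 (1.2 equiv)
Reagents that add atoms: none
Why: Proposed new method: Rh2(OAc)4 releases N2 from 10 to give a Rh2(OAc)4-bound carbenoid at the future C3, the hydroxyl oxygen of 16 adds to it, and the resulting oxonium ylide 17 (in equilibrium with its Z-enol) is intercepted at carbon by aldehyde 15, which the phosphoric acid activates by hydrogen bonding while its P=O oxygen holds the O–H of the ylide, so that the C3–O and C2–C3 bonds form in one operation and no ring closes. The closest known reaction types are the Rh2(OAc)4 and chiral phosphoric acid co-catalysed three-component Mannich-type coupling of diazoacetophenones with alcohols and imines, and the aldol-type trapping by aryl aldehydes of alcohol-derived oxonium ylides from aryl diazoacetates; new here is the pairing of an acceptor-only diazoketone with an aryl aldehyde under a chiral acid. Both new stereocentres (C2 and C3) are controlled by the chiral pocket of the acid in this acid-bridged open transition state: the aldehyde face it exposes fixes C2 as R, and the Z-enol geometry with the two aryl groups held apart should give the anti (2R,3R) relation. The step needs trapping to outrun the 1,2-proton shift that leads to plain O–H insertion, which is helped by the aryl ketone enol being longer lived than an ester-derived ylide, by the twofold excess of 15, and by the two prenyl groups that twist the 4-OMOM group of 15 out of conjugation so that the formyl group is not deactivated by resonance. It also needs the carbenoid to take the alcohol and not a prenyl double bond, which the far higher nucleophilicity of the hydroxyl group, the slow addition of 10 and the absence of any feasible intramolecular cyclopropanation secure. Should the anti selectivity be incomplete, C3 can still be equilibrated to the trans arrangement after ring closure in step 8.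

**Step 8**
Reactants: 18 (2R,3R)-1-[2-fluoro-4-(methoxymethoxy)-3-(3-methylbut-2-en-1-yl)phenyl]-3-hydroxy-2-[(4-methoxyphenyl)methoxy]-3-[4-(methoxymethoxy)-3,5-bis(3-methylbut-2-en-1-yl)phenyl]propan-1-one
Product: 19 (2R,3R)-7-(methoxymethoxy)-3-[(4-methoxyphenyl)methoxy]-2-[4-(methoxymethoxy)-3,5-bis(3-methylbut-2-en-1-yl)phenyl]-8-(3-methylbut-2-en-1-yl)-2,3-dihydro-4H-chromen-4-one
Conditions: Cs2CO3 (1.5 equiv), 4 Å MS, DMF, 0 °C to rt
Reagents that add atoms: none
Why: Intramolecular SNAr (addition–elimination through a Meisenheimer adduct, 6-exo closure of ring C): the C2 alkoxide displaces the fluoride that the ortho carbonyl group activates, no bond at C2 or C3 is broken so both centres are kept, and the anti pair should appear as the trans (diequatorial, thermodynamically preferred) chromanone.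

**Step 9**
Reactants: 19 (2R,3R)-7-(methoxymethoxy)-3-[(4-methoxyphenyl)methoxy]-2-[4-(methoxymethoxy)-3,5-bis(3-methylbut-2-en-1-yl)phenyl]-8-(3-methylbut-2-en-1-yl)-2,3-dihydro-4H-chromen-4-one
Product: 20 (2R,3R)-3-hydroxy-7-(methoxymethoxy)-2-[4-(methoxymethoxy)-3,5-bis(3-methylbut-2-en-1-yl)phenyl]-8-(3-methylbut-2-en-1-yl)-2,3-dihydro-4H-chromen-4-one
Conditions: DDQ (1.3 equiv), CH2Cl2–pH 7 buffer (10:1), 0 °C
Reagents that add atoms: none
Why: Oxidative PMB ether cleavage: DDQ abstracts hydride from the 4-methoxybenzylic position, the most easily oxidised site, and water hydrolyses the oxocarbenium ion, while the MOM-capped prenylated rings (ring A is further deactivated by the C4 carbonyl) should react far more slowly at 0 °C under buffered conditions.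

**Step 10**
Reactants: 20 (2R,3R)-3-hydroxy-7-(methoxymethoxy)-2-[4-(methoxymethoxy)-3,5-bis(3-methylbut-2-en-1-yl)phenyl]-8-(3-methylbut-2-en-1-yl)-2,3-dihydro-4H-chromen-4-one
Product: 21 (2R,3R)-3,7-dihydroxy-2-[4-hydroxy-3,5-bis(3-methylbut-2-en-1-yl)phenyl]-8-(3-methylbut-2-en-1-yl)-2,3-dihydro-4H-chromen-4-one (CNP0316331.1)
Conditions: HCl (1.25 M in MeOH), rt
Reagents that add atoms: none
Why: Acid-catalysed acetal exchange: both aryl MOM ethers are transferred to methanol as dimethoxymethane under dilute anhydrous HCl at room temperature, conditions under which ortho-prenyl phenols are usually not yet cyclised and under which C2 and C3 are not epimerised.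

**Compound list**
1 | 4-bromo-3-fluorophenol | Oc1ccc(Br)c(F)c1 | starting material
2 | 1-bromo-2-fluoro-4-(methoxymethoxy)benzene | COCOc1ccc(Br)c(F)c1 | intermediate
3 | prenyl bromide (1-bromo-3-methylbut-2-ene) | CC(C)=CCBr | starting material
4 | [3-bromo-2-fluoro-6-(methoxymethoxy)phenyl]lithium | [Li]c1c(OCOC)ccc(Br)c1F | intermediate
5 | 1-bromo-2-fluoro-4-(methoxymethoxy)-3-(3-methylbut-2-en-1-yl)benzene | COCOc1ccc(Br)c(F)c1CC=C(C)C | intermediate
6 | N-methoxy-N-methylacetamide | CC(=O)N(C)OC | starting material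
7 | [2-fluoro-4-(methoxymethoxy)-3-(3-methylbut-2-en-1-yl)phenyl]lithium | [Li]c1ccc(OCOC)c(CC=C(C)C)c1F | intermediate
8 | 1-[2-fluoro-4-(methoxymethoxy)-3-(3-methylbut-2-en-1-yl)phenyl]ethan-1-one | CC(=O)c1ccc(OCOC)c(CC=C(C)C)c1F | intermediate
9 | 4,4,4-trifluoro-1-[2-fluoro-4-(methoxymethoxy)-3-(3-methylbut-2-en-1-yl)phenyl]butane-1,3-dione | O=C(CC(=O)C(F)(F)F)c1ccc(OCOC)c(CC=C(C)C)c1F | intermediate
10 | 2-diazo-1-[2-fluoro-4-(methoxymethoxy)-3-(3-methylbut-2-en-1-yl)phenyl]ethan-1-one | [N-]=[N+]=CC(=O)c1ccc(OCOC)c(CC=C(C)C)c1F | intermediate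
11 | 3,5-dibromo-4-hydroxybenzaldehyde | O=Cc1cc(Br)c(O)c(Br)c1 | starting material
12 | 3,5-dibromo-4-(methoxymethoxy)benzaldehyde | O=Cc1cc(Br)c(OCOC)c(Br)c1 | intermediate
13 | tributyl(3-methylbut-2-en-1-yl)stannane | CCCC[Sn](CCCC)(CCCC)CC=C(C)C | starting material
14 | 3-bromo-4-(methoxymethoxy)-5-(3-methylbut-2-en-1-yl)benzaldehyde | O=Cc1cc(Br)c(OCOC)c(CC=C(C)C)c1 | intermediate
15 | 4-(methoxymethoxy)-3,5-bis(3-methylbut-2-en-1-yl)benzaldehyde | O=Cc1cc(CC=C(C)C)c(OCOC)c(CC=C(C)C)c1 | intermediate
16 | 4-methoxybenzyl alcohol | COc1ccc(CO)cc1 | starting material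
17 | oxonium ylide from 10 and 16 (2-oxo-2-aryl-ethanide bearing the protonated 4-methoxybenzyloxy group) | O=C([CH-][OH+]Cc1ccc(OC)cc1)c1ccc(OCOC)c(CC=C(C)C)c1F | intermediate
18 | (2R,3R)-1-[2-fluoro-4-(methoxymethoxy)-3-(3-methylbut-2-en-1-yl)phenyl]-3-hydroxy-2-[(4-methoxyphenyl)methoxy]-3-[4-(methoxymethoxy)-3,5-bis(3-methylbut-2-en-1-yl)phenyl]propan-1-one (anti) | O[C@H](c1cc(CC=C(C)C)c(OCOC)c(CC=C(C)C)c1)[C@@H](OCc1ccc(OC)cc1)C(=O)c1ccc(OCOC)c(CC=C(C)C)c1F | intermediate
19 | (2R,3R)-7-(methoxymethoxy)-3-[(4-methoxyphenyl)methoxy]-2-[4-(methoxymethoxy)-3,5-bis(3-methylbut-2-en-1-yl)phenyl]-8-(3-methylbut-2-en-1-yl)-2,3-dihydro-4H-chromen-4-one (trans) | CC(C)=CCc1cc([C@H]2Oc3c(ccc(OCOC)c3CC=C(C)C)C(=O)[C@@H]2OCc4ccc(OC)cc4)cc(CC=C(C)C)c1OCOC | intermediate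
20 | (2R,3R)-3-hydroxy-7-(methoxymethoxy)-2-[4-(methoxymethoxy)-3,5-bis(3-methylbut-2-en-1-yl)phenyl]-8-(3-methylbut-2-en-1-yl)-2,3-dihydro-4H-chromen-4-one | CC(C)=CCc1cc([C@H]2Oc3c(ccc(OCOC)c3CC=C(C)C)C(=O)[C@@H]2O)cc(CC=C(C)C)c1OCOC | intermediate
21 | (2R,3R)-3,7-dihydroxy-2-[4-hydroxy-3,5-bis(3-methylbut-2-en-1-yl)phenyl]-8-(3-methylbut-2-en-1-yl)-2,3-dihydro-4H-chromen-4-one | CC(C)=CCc1cc([C@H]2Oc3c(ccc(O)c3CC=C(C)C)C(=O)[C@@H]2O)cc(CC=C(C)C)c1O | target

**Step count**
Total: 10 steps. Longest linear sequence: 8 steps (steps 1, 2, 3, 4, 7, 8, 9, 10); the ring B branch (steps 5 and 6) joins at step 7.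

**Steps most likely to fail**
In the fallbacks, ArA stands for 2-fluoro-4-(methoxymethoxy)-3-(3-methylbut-2-en-1-yl)phenyl and ArB for 4-(methoxymethoxy)-3,5-bis(3-methylbut-2-en-1-yl)phenyl.

1. Step 7. The oxonium ylide may collapse by 1,2-proton shift before the aldehyde adds, which gives only O–H insertion, or the acid may give weak facial control. The fallback forms the same C2–C3 bond by an auxiliary-controlled Evans syn aldol reaction, uses known chemistry throughout, sets out from aldehyde 15 and aryl bromide 5, and comes back at 19.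
   - Commercial [(4-methoxybenzyl)oxy]acetic acid is coupled, as its pivaloyl mixed anhydride, with N-lithiated (S)-4-benzyl-1,3-oxazolidin-2-one to give the glycolyl imide (4S)-4-benzyl-3-{[(4-methoxyphenyl)methoxy]acetyl}-1,3-oxazolidin-2-one F1.
   - Its Z boron enolate (Bu2BOTf, Et3N, CH2Cl2, −78 °C) should add to 15 through a chair transition state to give the syn aldol imide (4S)-4-benzyl-3-{(2S,3R)-3-ArB-3-hydroxy-2-[(4-methoxyphenyl)methoxy]propanoyl}-1,3-oxazolidin-2-one F2, in which the carbinol carbon (the later C2) already has the R configuration.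
   - AlMe3 and MeNH(OMe)·HCl should convert F2 into the Weinreb amide (2S,3R)-3-ArB-3-hydroxy-N-methoxy-2-[(4-methoxyphenyl)methoxy]-N-methylpropanamide F3.
   - An excess of aryllithium 7, made from 5 as in step 3, should then give the syn ketone (2S,3R)-1-ArA-3-ArB-3-hydroxy-2-[(4-methoxyphenyl)methoxy]propan-1-one F4, the C3 epimer of 18.
   - Ring closure under the conditions of step 8 should give the cis chromanone (2R,3S)-7-(methoxymethoxy)-3-[(4-methoxyphenyl)methoxy]-2-ArB-8-(3-methylbut-2-en-1-yl)-2,3-dihydro-4H-chromen-4-one F5. Equilibration at C3 through the enol (DBU, toluene, rt) should then lead to the trans isomer 19.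

2. Step 8. Retro-aldol fragmentation of the alkoxide, which would erode both centres, or enolisation at C3 may compete with ring closure, above all if the displacement needs heating. The fallback hides the nucleophile as a silyl ether and frees it only in catalytic amounts; it sets out from 18 and comes back at 19. TMSCl and imidazole in CH2Cl2 should give the trimethylsilyl ether (2R,3R)-1-ArA-3-ArB-2-[(4-methoxyphenyl)methoxy]-3-[(trimethylsilyl)oxy]propan-1-one F6. A catalytic amount of Bu4N[Ph3SiF2] in THF at −20 °C then removes the silyl group; the alkoxide closes ring C, and the fluoride leaving the arene desilylates the next molecule. No stoichiometric base is present, and the product is 19.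

3. Step 10. Protic acid may cyclise the freed phenols onto the neighbouring prenyl groups (chroman formation) or add methanol across the double bonds. The fallback exchanges the acetals for silyl groups without protic acid; it sets out from 20 and comes back at 21. TMSOTf and 2,2′-bipyridyl in MeCN at 0 °C should convert both aryl MOM ethers into aryl silyl ethers and silylate the C3 hydroxyl, giving the tris(trimethylsilyl) ether (2R,3R)-3,7-bis[(trimethylsilyl)oxy]-2-{3,5-bis(3-methylbut-2-en-1-yl)-4-[(trimethylsilyl)oxy]phenyl}-8-(3-methylbut-2-en-1-yl)-2,3-dihydro-4H-chromen-4-one F7. Water with a trace of citric acid in THF should then hydrolyse F7 to 21.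

**Further compounds**
F1 | step 7 | (4S)-4-benzyl-3-{[(4-methoxyphenyl)methoxy]acetyl}-1,3-oxazolidin-2-one | COc1ccc(COCC(=O)N2[C@@H](Cc3ccccc3)COC2=O)cc1
F2 | step 7 | (4S)-4-benzyl-3-{(2S,3R)-3-hydroxy-2-[(4-methoxyphenyl)methoxy]-3-[4-(methoxymethoxy)-3,5-bis(3-methylbut-2-en-1-yl)phenyl]propanoyl}-1,3-oxazolidin-2-one | O[C@H](c1cc(CC=C(C)C)c(OCOC)c(CC=C(C)C)c1)[C@H](OCc1ccc(OC)cc1)C(=O)N1[C@@H](Cc2ccccc2)COC1=O
F3 | step 7 | (2S,3R)-3-hydroxy-N-methoxy-2-[(4-methoxyphenyl)methoxy]-3-[4-(methoxymethoxy)-3,5-bis(3-methylbut-2-en-1-yl)phenyl]-N-methylpropanamide | O[C@H](c1cc(CC=C(C)C)c(OCOC)c(CC=C(C)C)c1)[C@H](OCc1ccc(OC)cc1)C(=O)N(C)OC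
F4 | step 7 | (2S,3R)-1-[2-fluoro-4-(methoxymethoxy)-3-(3-methylbut-2-en-1-yl)phenyl]-3-hydroxy-2-[(4-methoxyphenyl)methoxy]-3-[4-(methoxymethoxy)-3,5-bis(3-methylbut-2-en-1-yl)phenyl]propan-1-one | O[C@H](c1cc(CC=C(C)C)c(OCOC)c(CC=C(C)C)c1)[C@H](OCc1ccc(OC)cc1)C(=O)c1ccc(OCOC)c(CC=C(C)C)c1F
F5 | step 7 | (2R,3S)-7-(methoxymethoxy)-3-[(4-methoxyphenyl)methoxy]-2-[4-(methoxymethoxy)-3,5-bis(3-methylbut-2-en-1-yl)phenyl]-8-(3-methylbut-2-en-1-yl)-2,3-dihydro-4H-chromen-4-one | CC(C)=CCc1cc([C@H]2Oc3c(ccc(OCOC)c3CC=C(C)C)C(=O)[C@H]2OCc4ccc(OC)cc4)cc(CC=C(C)C)c1OCOC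
F6 | step 8 | (2R,3R)-1-[2-fluoro-4-(methoxymethoxy)-3-(3-methylbut-2-en-1-yl)phenyl]-2-[(4-methoxyphenyl)methoxy]-3-[4-(methoxymethoxy)-3,5-bis(3-methylbut-2-en-1-yl)phenyl]-3-[(trimethylsilyl)oxy]propan-1-one | C[Si](C)(C)O[C@H](c1cc(CC=C(C)C)c(OCOC)c(CC=C(C)C)c1)[C@@H](OCc1ccc(OC)cc1)C(=O)c1ccc(OCOC)c(CC=C(C)C)c1F
F7 | step 10 | (2R,3R)-3,7-bis[(trimethylsilyl)oxy]-2-{3,5-bis(3-methylbut-2-en-1-yl)-4-[(trimethylsilyl)oxy]phenyl}-8-(3-methylbut-2-en-1-yl)-2,3-dihydro-4H-chromen-4-one | CC(C)=CCc1cc([C@H]2Oc3c(ccc(O[Si](C)(C)C)c3CC=C(C)C)C(=O)[C@@H]2O[Si](C)(C)C)cc(CC=C(C)C)c1O[Si](C)(C)C
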